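## Structural features

Sigmoidin D (19) is a (2S)-5,7-dihydroxyflavanone: ring A, a phloroglucinol-type benzo ring, is fused through C4a and C8a to the dihydropyranone ring C (O1, C2, C3, C4=O). C2 carries ring B, which is also the benzo ring of a 2,2-dimethylchroman-3-ol (ring D); C1' of ring B is C6'' of the chroman, the chroman oxygen stands para to C1' and the free 8''-hydroxyl meta to it. The two stereocentres, C2 (S) and C3'' (S), lie five bonds apart across ring B, neither has a stereogenic neighbour, and neither can direct the other, so each needs its own source of absolute configuration. C2 is the fragile point: it is a benzylic ether carbon β to the ketone, so base opens ring C to the chalcone by retro-oxa-Michael reaction, and acid can ionise the C2–O1 bond because ring B has an oxygen para to C1'. The free phenols of ring A and the catechol-like oxygenation of ring B are nucleophilic and oxidisable, and the secondary alcohol sits next to the quaternary C2''. The real difficulty is to set the isolated, labile C2 centre in absolute terms and then to reach 19 without base or strong acid. The plan uses the fact that ring C consists of a salicyl unit (O1, C8a, C4a and the carbonyl carbon C4, all from a ring A aldehyde) plus a two-carbon edge C2–C3 that is a vinyl group on ring B; the C3''–OH next to the gem-dimethyl carbon maps onto the alkene of a 2,2-dimethylchromene.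

## Logic of the disconnections

19 ⇒ 18. No skeletal bond is cut; the four O–CH2Ph bonds are restored. One kind of protecting group on all four hydroxyls allows a single neutral release, which avoids the base that would open ring C. The demand is that the last step spares the benzylic C2–O1 bond and the ketone.

18 ⇒ 17 ⇒ 16. The C4 carbonyl is taken back to the C4 alcohol and then to the C4 methyl ether. C4 leaves the ring-forming step at the acetal oxidation level, and its stereocentre is erased again, so only C2 has to be right. The demand is that solvolysis ionises the C4–O bond and not C2–O1.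

16 ⇒ 2 + 13. The cuts are C3–C4 and O1–C2, through 15 and 14. This divides the molecule into two aromatic halves of similar size, closes ring C, and creates C2 in the same step, after all harsh chemistry on ring D is finished. The demand is catalyst-controlled choice of the styrene face at C2 and addition of the cation to the unsubstituted alkene carbon.

2 ⇒ 1. Two O–benzyl bonds are cut. The hydroxyl that stays free is the hydrogen-bonded one, which is the future O1 and the anchor for the chiral anion. The demand is that alkylation stops at the diether.

13 ⇒ 12. The aryl–vinyl bond at C6'' is cut. A bromide is inert to every step that builds ring D, whereas an aldehyde or a vinyl group would not survive epoxidation and hydride. The demand is a cross-coupling on an electron-rich aryl bromide.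

12 ⇒ 11 ⇒ 10 ⇒ 9. The O–benzyl bond is removed, the C4''–H bond is traced to the C4''–O bond of an epoxide, and the epoxide to the C3''=C4'' alkene. The C3'' stereocentre thus comes from a flat cis alkene of the class that manganese salen catalysts differentiate best. The demand is hydride attack at the benzylic epoxide carbon only.

9 ⇒ 7 ⇒ 4 + 5. The C4a''–C4'' bond (sigmatropic step, through 8) and the O–CMe2 bond (etherification, through 6) are cut. Ring D becomes a phenol and a five-carbon alcohol. The demand is a single free ortho position, which 4 provides.

4 ⇒ 3. The C–Br bond is cut. The demand is bromination para to the free hydroxyl.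

## Other disconnections considered

Alternative 1: The C3''–O bond is traced, through an epoxide, to the C3''=C4'' alkene of a chromene already attached to the finished flavanone, A1, (2S)-5,7-bis(benzyloxy)-2-[8-(benzyloxy)-2,2-dimethyl-2H-chromen-6-yl]chroman-4-one. In the forward step the chiral (salen)MnCl complex of trivalent manganese, with mCPBA and N-methylmorpholine N-oxide at low temperature, would epoxidise A1 to the cis-epoxide A2, (2S)-5,7-bis(benzyloxy)-2-[(3S,4S)-8-(benzyloxy)-3,4-epoxy-2,2-dimethylchroman-6-yl]chroman-4-one.
- In favour: the alkene is of the same privileged class, ring B stays achiral until late, and one hydrogenolysis could open the benzylic C4''–O bond and remove the benzyl groups together.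
- Against: the oxidant meets an electron-rich flavanone (ring A, benzylic C2–H, aryl ketone). Any shortfall in selectivity gives a C3'' epimer that is a diastereomer with the centres five bonds apart, which would be hard to remove. The question of C2 also stays open: the chromene alkene of a ring B precursor is itself an electron-rich styrene and would compete as the 2π partner in an oxocarbenium cycloaddition.
- Comparison: on the stereo-defining reaction the two plans are equals, since the chosen plan uses the same epoxidation at step 5. Alternative 1 is the better in end-game step economy. The chosen plan is the better in setting C3'' on a small bromide (11) whose enantiomeric purity can be raised before the fragments meet, and in keeping oxidants away from the flavanone.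

Alternative 2: The aryl–CH2 bond C5'–C4'' of ring D is cut. In the forward step BF3·OEt2 would activate the terminal epoxide of the tertiary aryl ether A3, (S)-2-{2-[2-(benzyloxy)-4-bromophenoxy]propan-2-yl}oxirane, and the arene carbon ortho to the ether oxygen would attack the epoxide CH2 to give A4, (3S)-8-(benzyloxy)-6-bromo-2,2-dimethylchroman-3-ol, which is the same compound as 11.
- In favour: the carbinol carbon is not involved in bond formation, the position of the hydroxyl is unambiguous, and no high-temperature rearrangement or hydride is needed. A3 could come from 7 by semi-hydrogenation, epoxidation and hydrolytic kinetic resolution with (salen)Co(OAc), a complex of trivalent cobalt.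
- Against: the attacking carbon is activated by one ortho oxygen only and is meta to both the benzyloxy group and bromine. A Lewis acid prefers to develop charge at the internal epoxide carbon, which invites a Meinwald shift or fluoride opening. The tertiary alkyl aryl ether can ionise back to 4, and a resolution discards half of the material.
- Comparison: after A4 the two plans are identical, so the end-games are equal. Alternative 2 is the better in the certainty of the hydroxyl position and in the level of enantiomeric purity a resolution can reach. The chosen plan is the better in step count from 4 to 11 (four steps against five, without the loss of half the material) and in mechanistic security, since the Claisen cascade and the epoxidation are used on their standard substrates.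

Alternative 3: The bonds C4a–C5 and C8–C8a are cut, so ring A is built last. The aldehyde A5, (3S)-3,8-bis(benzyloxy)-2,2-dimethylchroman-6-carbaldehyde, would give by catalytic asymmetric hetero-Diels–Alder reaction and α-bromination the bromo enone A6, (2S)-2-[(3S)-3,8-bis(benzyloxy)-2,2-dimethylchroman-6-yl]-5-bromo-2,3-dihydro-4H-pyran-4-one. In the forward key step A6 would act as dienophile towards A7, 1-methoxy-1,3-bis(trimethylsilyloxy)buta-1,3-diene, and loss of HBr, methanol and the silyl groups would give A8, (2S)-2-[(3S)-3,8-bis(benzyloxy)-2,2-dimethylchroman-6-yl]-5,7-dihydroxychroman-4-one.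
- In favour: C2 would be set by a reaction class of established scope, ring A arrives with free phenols, and only two benzyl ethers remain.
- Against: the C5=C6 bond of A6 is a vinylogous ester and a poor dienophile. The diene may stop at a Mukaiyama–Michael adduct. Elimination of the ring oxygen from C8a instead of bromide from C4a would open ring C. The aromatisation cascade releases acid and needs heat or base, conditions under which a 2-aryl dihydropyranone with a para-oxygenated aryl group can lose its C2 configuration.
- Comparison: Alternative 3 is the better in that its enantio-determining step is known chemistry, whereas that of the chosen plan is not. The step counts are about equal. The chosen plan is the better in buying ring A ready-made and in creating C2 only after all forcing steps, so the centre is not carried through an elimination cascade.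

Key step: step 9

Assumption: the sense of induction of the chiral acid in step 9 cannot be deduced from precedent; the enantiomer meant is the one that gives the 2S series.
Remark: the descriptors were recomputed from the structures: 13 is 3S, 16 is 2S,4S (the 2,4-cis isomer) with 3''S, and 19 is 2S,3''S; no structure needed correction.
Remark: 17 is drawn without a descriptor at C4 because the solvolysis should give both epimers and both are oxidised to 18.
Remark: 13 is reached through an aryl bromide and not through an aldehyde, because the bromide is inert to hypochlorite and hydride.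
Remark: (S,S)-(salen)MnCl is the chloride of trivalent manganese with (S,S)-N,N'-bis(3,5-di-tert-butylsalicylidene)cyclohexane-1,2-diamine; TRIP is 3,3'-bis(2,4,6-triisopropylphenyl)-1,1'-binaphthyl-2,2'-diyl hydrogen phosphate.

## Route

Step 1
Reactants: 1 2,4,6-trihydroxybenzaldehyde
Product: 2 2,4-bis(benzyloxy)-6-hydroxybenzaldehyde
Conditions: BnBr (2.05 equiv), K2CO3, DMF, 0 °C → rt
Reagents that add atoms: benzyl bromide, BrCc1ccccc1
Why: Williamson etherification; the 4-OH is the most acidic and reacts first, one ortho-OH follows, and the last hydroxyl is held in a hydrogen bond to the formyl oxygen, so alkylation should stop at the diether.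

Step 2
Reactants: 3 2-(benzyloxy)phenol
Product: 4 2-(benzyloxy)-4-bromophenol
Conditions: NBS (1.0 equiv), MeCN, −10 °C → rt
Reagents that add atoms: N-bromosuccinimide, O=C1CCC(=O)N1Br
Why: Electrophilic aromatic bromination; the free hydroxyl is the stronger para director, so bromine should enter para to OH and meta to the benzyloxy group, as in the analogous bromination of guaiacol.

Step 3
Reactants: 4 2-(benzyloxy)-4-bromophenol; 5 2-methylbut-3-yn-2-ol
Product: 7 2-(benzyloxy)-4-bromo-1-[(2-methylbut-3-yn-2-yl)oxy]benzene, via trifluoroacetate ester 6 (not isolated)
Conditions: 5, (CF3CO)2O, DBU, MeCN, −5 °C; then 4, CuCl2·2H2O (0.1 mol %), DBU, MeCN, −5 → 0 °C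
Reagents that add atoms: none
Why: Copper-catalysed propargylic etherification: 5 is acylated to 6 in the flask, its copper acetylide ionises at the tertiary carbon and the phenoxide of 4 captures it, which is the standard entry to tertiary propargyl aryl ethers where SN2 alkylation is not possible; no atom of the anhydride remains in 7.

Step 4
Reactants: 7 2-(benzyloxy)-4-bromo-1-[(2-methylbut-3-yn-2-yl)oxy]benzene
Product: 9 8-(benzyloxy)-6-bromo-2,2-dimethyl-2H-chromene, via allenylphenol 8 (not isolated)
Conditions: PhNEt2, 185 °C
Reagents that add atoms: none
Why: Aromatic propargyl Claisen rearrangement to the only free ortho carbon gives allenylphenol 8, which undergoes a 1,5-hydrogen shift and oxa-6π electrocyclisation; the other ortho position carries the benzyloxy group, so only one chromene can form.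

Step 5
Reactants: 9 8-(benzyloxy)-6-bromo-2,2-dimethyl-2H-chromene
Product: 10 (3S,4S)-8-(benzyloxy)-6-bromo-3,4-epoxy-2,2-dimethylchroman
Conditions: (S,S)-(salen)MnCl (4 mol %), aq NaOCl (pH 11.3), 4-phenylpyridine N-oxide, CH2Cl2, 0 °C
Reagents that add atoms: sodium hypochlorite, [Na+].[O-]Cl
Why: Jacobsen epoxidation; 2,2-dimethylchromenes are cis, aryl-conjugated alkenes of the kind this catalyst differentiates best, the (S,S) catalyst is expected to give the (3S,4S) epoxide and so fixes C3'', and the basic two-phase medium protects the acid-labile benzylic epoxide.

Step 6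
Reactants: 10 (3S,4S)-8-(benzyloxy)-6-bromo-3,4-epoxy-2,2-dimethylchroman
Product: 11 (3S)-8-(benzyloxy)-6-bromo-2,2-dimethylchroman-3-ol
Conditions: LiAlH4, THF, 0 °C
Reagents that add atoms: none
Why: SN2 opening of the epoxide by hydride at the activated benzylic C4, while C3 is shielded by the adjacent quaternary carbon; the C3–O bond is not touched, so the 3S configuration is retained, and the low temperature should spare the aryl bromide.

Step 7
Reactants: 11 (3S)-8-(benzyloxy)-6-bromo-2,2-dimethylchroman-3-ol
Product: 12 (3S)-3,8-bis(benzyloxy)-6-bromo-2,2-dimethylchroman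
Conditions: NaH, BnBr, n-Bu4NI (cat.), DMF, 0 °C → rt
Reagents that add atoms: benzyl bromide, BrCc1ccccc1
Why: Williamson etherification of the secondary alkoxide; the stereocentre takes no part in bond formation, and the benzyl ether keeps the alcohol out of the acid chemistry of step 9.

Step 8
Reactants: 12 (3S)-3,8-bis(benzyloxy)-6-bromo-2,2-dimethylchroman
Product: 13 (3S)-3,8-bis(benzyloxy)-6-ethenyl-2,2-dimethylchroman
Conditions: CH2=CHBF3K, PdCl2(dppf)·CH2Cl2 (3 mol %), Cs2CO3, THF/H2O 9:1, 80 °C
Reagents that add atoms: potassium vinyltrifluoroborate, C=C[B-](F)(F)F.[K+]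
Why: Suzuki–Miyaura vinylation of an aryl bromide with no ortho substituent; the basic medium leaves the benzyl ethers and the stereocentre untouched.

Step 9
Reactants: 2 2,4-bis(benzyloxy)-6-hydroxybenzaldehyde; 13 (3S)-3,8-bis(benzyloxy)-6-ethenyl-2,2-dimethylchroman
Product: 16 (2S,4S)-5,7-bis(benzyloxy)-2-[(3S)-3,8-bis(benzyloxy)-2,2-dimethylchroman-6-yl]-4-methoxychroman, via dimethyl acetal 14 (not isolated), via oxocarbenium ion 15 (not isolated)
Conditions: 13 (1.3 equiv), TRIP (10 mol %, its enantiomer chosen for 2S), 5 Å MS, toluene, −20 °C; slow addition of 2 and HC(OMe)3 (2 equiv); −20 → 0 °C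
Reagents that add atoms: trimethyl orthoformate, COC(OC)OC
Why: Proposed new method: the acid and the orthoformate convert the chelated aldehyde 2 into acetal 14, which loses methanol to the ortho-quinone methide oxocarbenium ion 15, a cation stabilised by the three ring oxygens and paired with the chiral phosphate that is hydrogen bonded to the free phenol. The unsubstituted terminus of styrene 13 adds to the cationic carbon (C3–C4), which places the charge on the carbon para to the chroman oxygen, and the phenol oxygen closes O1–C2, either within the same asynchronous inverse-demand oxa-[4+2] event or immediately afterwards. The closest known reactions are the achiral acid-catalysed three-component assembly of 4-alkoxyflavans from salicylaldehydes, orthoformates and styrenes, and the chiral phosphoric acid catalysed [4+2] cycloadditions of ortho-quinone methides with styrenes; their combination, an acetal-derived cation with an intermolecular styrene under a chiral anion, is the new element. Ring C closes as a six-membered ring that contains both former vinyl carbons (6-endo with respect to the alkene; in the stepwise limit a chair-like capture of the C2 benzylic cation by the phenol oxygen). C2 is controlled by the catalyst: the phosphate bound to the phenol hydroxyl shields one face of the heterodiene, and an endo approach of the aryl group then decides which face of the styrene carbon meets oxygen; C4 follows from the endo preference (2,4-cis expected) and is of no consequence because it is oxidised later. The step needs regioselectivity, which the para oxygen of ring B secures; chemoselectivity for the styrene over the electron-rich arenes, which the slow addition of 2 and the excess of 13 should favour; and enantioface selectivity at C2, which is the unproven element. The remote 3S centre of 13 cannot steer C2 but makes the two C2 epimers diastereomers, so the selectivity can be read directly and, if necessary, improved by chromatography or crystallisation.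

Step 10
Reactants: 16 (2S,4S)-5,7-bis(benzyloxy)-2-[(3S)-3,8-bis(benzyloxy)-2,2-dimethylchroman-6-yl]-4-methoxychroman
Product: 17 (2S)-5,7-bis(benzyloxy)-2-[(3S)-3,8-bis(benzyloxy)-2,2-dimethylchroman-6-yl]chroman-4-ol (both C4 epimers)
Conditions: TsOH·H2O (5 mol %), THF/H2O 3:1, 0.02 M, rt
Reagents that add atoms: water, O
Why: SN1 solvolysis: the C4 methoxy group sits on a benzylic carbon flanked by O1, the 5-benzyloxy and the 7-benzyloxy donors, so trace acid ionises it and water in large excess captures the cation; C2–O1 is supported by one para oxygen only and should stay intact, and either C4 epimer serves.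

Step 11
Reactants: 17 (2S)-5,7-bis(benzyloxy)-2-[(3S)-3,8-bis(benzyloxy)-2,2-dimethylchroman-6-yl]chroman-4-ol
Product: 18 (2S)-5,7-bis(benzyloxy)-2-[(3S)-3,8-bis(benzyloxy)-2,2-dimethylchroman-6-yl]chroman-4-one
Conditions: Dess–Martin periodinane, pyridine, CH2Cl2, 0 °C → rt
Reagents that add atoms: none
Why: Dess–Martin oxidation of a secondary benzylic alcohol; both C4 epimers converge on the ketone, pyridine buffers the acetic acid released so that the labile alcohol does not ionise, and C2 is not enolisable.

Step 12
Reactants: 18 (2S)-5,7-bis(benzyloxy)-2-[(3S)-3,8-bis(benzyloxy)-2,2-dimethylchroman-6-yl]chroman-4-one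
Product: 19 sigmoidin D
Conditions: H2 (1 atm), Pd(OH)2/C, EtOAc/MeOH 1:1, rt
Reagents that add atoms: none
Why: Catalytic hydrogenolysis of the three aryl benzyl ethers and the one alkyl benzyl ether under neutral conditions, which avoids the base-induced chalcone opening that would racemise C2; the reaction is stopped when the last ether has gone, to spare the benzylic C2–O1 bond.

## Compound list

1 | 2,4,6-trihydroxybenzaldehyde | O=Cc1c(O)cc(O)cc1O | starting material
2 | 2,4-bis(benzyloxy)-6-hydroxybenzaldehyde | O=Cc1c(O)cc(OCc2ccccc2)cc1OCc1ccccc1 | intermediate
3 | 2-(benzyloxy)phenol | Oc1ccccc1OCc1ccccc1 | starting material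
4 | 2-(benzyloxy)-4-bromophenol | Oc1ccc(Br)cc1OCc1ccccc1 | intermediate
5 | 2-methylbut-3-yn-2-ol | CC(C)(O)C#C | starting material
6 | 2-methylbut-3-yn-2-yl trifluoroacetate (formed in the flask) | CC(C)(OC(=O)C(F)(F)F)C#C | intermediate
7 | 2-(benzyloxy)-4-bromo-1-[(2-methylbut-3-yn-2-yl)oxy]benzene | CC(C)(Oc1ccc(Br)cc1OCc1ccccc1)C#C | intermediate
8 | 2-(benzyloxy)-4-bromo-6-(3-methylbuta-1,2-dien-1-yl)phenol (formed in the flask) | CC(C)=C=Cc1cc(Br)cc(OCc2ccccc2)c1O | intermediate
9 | 8-(benzyloxy)-6-bromo-2,2-dimethyl-2H-chromene | CC1(C)C=Cc2cc(Br)cc(OCc3ccccc3)c2O1 | intermediate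
10 | (3S,4S)-8-(benzyloxy)-6-bromo-3,4-epoxy-2,2-dimethylchroman | CC1(C)Oc2c(OCc3ccccc3)cc(Br)cc2[C@@H]2O[C@H]12 | intermediate
11 | (3S)-8-(benzyloxy)-6-bromo-2,2-dimethylchroman-3-ol | CC1(C)Oc2c(OCc3ccccc3)cc(Br)cc2C[C@@H]1O | intermediate
12 | (3S)-3,8-bis(benzyloxy)-6-bromo-2,2-dimethylchroman | CC1(C)Oc2c(OCc3ccccc3)cc(Br)cc2C[C@@H]1OCc1ccccc1 | intermediate
13 | (3S)-3,8-bis(benzyloxy)-6-ethenyl-2,2-dimethylchroman | CC1(C)Oc2c(OCc3ccccc3)cc(C=C)cc2C[C@@H]1OCc1ccccc1 | intermediate
14 | 3,5-bis(benzyloxy)-2-(dimethoxymethyl)phenol (formed in the flask) | COC(OC)c1c(O)cc(OCc2ccccc2)cc1OCc1ccccc1 | intermediate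
15 | {[2,4-bis(benzyloxy)-6-hydroxyphenyl]methylidene}(methyl)oxonium, cation of the chiral phosphate ion pair (formed in the flask) | C[O+]=Cc1c(O)cc(OCc2ccccc2)cc1OCc1ccccc1 | intermediate
16 | (2S,4S)-5,7-bis(benzyloxy)-2-[(3S)-3,8-bis(benzyloxy)-2,2-dimethylchroman-6-yl]-4-methoxychroman | CC1(C)Oc2c(OCc3ccccc3)cc([C@@H]3C[C@H](OC)c4c(OCc5ccccc5)cc(OCc5ccccc5)cc4O3)cc2C[C@@H]1OCc1ccccc1 | intermediate
17 | (2S)-5,7-bis(benzyloxy)-2-[(3S)-3,8-bis(benzyloxy)-2,2-dimethylchroman-6-yl]chroman-4-ol, both C4 epimers | CC1(C)Oc2c(OCc3ccccc3)cc([C@@H]3CC(O)c4c(OCc5ccccc5)cc(OCc5ccccc5)cc4O3)cc2C[C@@H]1OCc1ccccc1 | intermediate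
18 | (2S)-5,7-bis(benzyloxy)-2-[(3S)-3,8-bis(benzyloxy)-2,2-dimethylchroman-6-yl]chroman-4-one | CC1(C)Oc2c(OCc3ccccc3)cc([C@@H]3CC(=O)c4c(OCc5ccccc5)cc(OCc5ccccc5)cc4O3)cc2C[C@@H]1OCc1ccccc1 | intermediate
19 | sigmoidin D, (2S)-5,7-dihydroxy-2-[(3S)-3,8-dihydroxy-2,2-dimethylchroman-6-yl]chroman-4-one | CC1(C)Oc2c(O)cc([C@@H]3CC(=O)c4c(O)cc(O)cc4O3)cc2C[C@@H]1O | target

## Step count and risk

Total: 12 steps. Longest linear sequence: 11 steps (3 → 4 → 7 → 9 → 10 → 11 → 12 → 13 → 16 → 17 → 18 → 19); the second branch (1 → 2) is one step and joins at step 9.

Step 9 (key step, proposed new method). The most likely failure is poor enantioface discrimination at C2. The ion pair may be too loose at the moment of C–O closure, an achiral background pathway may compete, or the product may erode by reversible ionisation of the C2–O1 bond. Competing consumption of the cation by Friedel–Crafts attack of the electron-rich rings, and cationic oligomerisation of the styrene, would lower the yield. Fallback in known chemistry, setting out from 12 and rejoining at 18: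
- Bromine–lithium exchange on 12 (n-BuLi, THF, −78 °C), B(OiPr)3 and acidic work-up would give [(3S)-3,8-bis(benzyloxy)-2,2-dimethylchroman-6-yl]boronic acid F1.
- Benzylation of commercial 5,7-dihydroxy-4H-chromen-4-one (BnBr, K2CO3, DMF, 60 °C) would give 5,7-bis(benzyloxy)-4H-chromen-4-one F2.
- Rhodium-catalysed asymmetric 1,4-addition of F1 to F2 ([RhCl(C2H4)2]2, a chiral bisphosphine, aq KOH, CH2Cl2, rt), a known way to 2-arylchroman-4-ones, would form the C2–C1' bond under ligand control and give 18 directly. Steps 8 to 11 then fall away.

Step 10. The long-lived C4 cation may lose a proton from C3 (elimination to the 2H-chromene) or be captured by ring A of a second molecule (dimerisation) instead of by water. Fallback, setting out from 16 and rejoining at 18: oxidative hydride abstraction from C4 with DDQ in CH2Cl2/pH 7 buffer at 0 °C, a known oxidation of benzylic ethers to carbonyl compounds. The axial C4–H of the 2,4-cis isomer is aligned with ring A, and the methoxy oxocarbenium ion is hydrolysed to the ketone, so 17 is bypassed and no new compound is made (F0).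

Step 12. Over-reduction is the main danger: hydrogenolysis of the benzylic C2–O1 bond while the slow alkyl benzyl ether is still being cleaved. Fallback, setting out from 18 and ending at 19: non-reductive debenzylation with BCl3 and pentamethylbenzene as cation scavenger in CH2Cl2 at −78 °C. No new compound is made (F0).

Step 1. Over-alkylation to the triether and C-benzylation of the phloroglucinol ring may lower the selectivity. Fallback, setting out from 1 and rejoining at 2: exhaustive O-benzylation (BnBr, K2CO3, DMF, 60 °C) to 2,4,6-tris(benzyloxy)benzaldehyde F3, then chelation-directed removal of one ortho benzyl group with MgBr2·OEt2 in toluene/Et2O.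

Step 8. The product styrene may be lost by Heck-type coupling with unreacted 12 or by polymerisation at 80 °C. Fallback, setting out from 12 and rejoining at 13: bromine–lithium exchange (n-BuLi, THF, −78 °C) and DMF to (3S)-3,8-bis(benzyloxy)-2,2-dimethylchroman-6-carbaldehyde F4, then Wittig methylenation (Ph3PCH3Br, KOtBu, THF, 0 °C).

## Further compounds

F1 | step 9 | [(3S)-3,8-bis(benzyloxy)-2,2-dimethylchroman-6-yl]boronic acid | CC1(C)Oc2c(OCc3ccccc3)cc(B(O)O)cc2C[C@@H]1OCc1ccccc1
F2 | step 9 | 5,7-bis(benzyloxy)-4H-chromen-4-one | O=c1ccoc2cc(OCc3ccccc3)cc(OCc3ccccc3)c12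
F0 | step 10 | none | none
F0 | step 12 | none | none
F3 | step 1 | 2,4,6-tris(benzyloxy)benzaldehyde | O=Cc1c(OCc2ccccc2)cc(OCc2ccccc2)cc1OCc1ccccc1
F4 | step 8 | (3S)-3,8-bis(benzyloxy)-2,2-dimethylchroman-6-carbaldehyde | CC1(C)Oc2c(OCc3ccccc3)cc(C=O)cc2C[C@@H]1OCc1ccccc1
A1 | alternative 1 | (2S)-5,7-bis(benzyloxy)-2-[8-(benzyloxy)-2,2-dimethyl-2H-chromen-6-yl]chroman-4-one | CC1(C)C=Cc2cc([C@@H]3CC(=O)c4c(OCc5ccccc5)cc(OCc5ccccc5)cc4O3)cc(OCc3ccccc3)c2O1
A2 | alternative 1 | (2S)-5,7-bis(benzyloxy)-2-[(3S,4S)-8-(benzyloxy)-3,4-epoxy-2,2-dimethylchroman-6-yl]chroman-4-one | CC1(C)Oc2c(OCc3ccccc3)cc([C@@H]3CC(=O)c4c(OCc5ccccc5)cc(OCc5ccccc5)cc4O3)cc2[C@@H]2O[C@H]12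
A3 | alternative 2 | (S)-2-{2-[2-(benzyloxy)-4-bromophenoxy]propan-2-yl}oxirane | CC(C)(Oc1ccc(Br)cc1OCc1ccccc1)[C@@H]1CO1
A4 | alternative 2 | (3S)-8-(benzyloxy)-6-bromo-2,2-dimethylchroman-3-ol | CC1(C)Oc2c(OCc3ccccc3)cc(Br)cc2C[C@@H]1O
A5 | alternative 3 | (3S)-3,8-bis(benzyloxy)-2,2-dimethylchroman-6-carbaldehyde | CC1(C)Oc2c(OCc3ccccc3)cc(C=O)cc2C[C@@H]1OCc1ccccc1
A6 | alternative 3 | (2S)-2-[(3S)-3,8-bis(benzyloxy)-2,2-dimethylchroman-6-yl]-5-bromo-2,3-dihydro-4H-pyran-4-one | CC1(C)Oc2c(OCc3ccccc3)cc([C@@H]3CC(=O)C(Br)=CO3)cc2C[C@@H]1OCc1ccccc1
A7 | alternative 3 | 1-methoxy-1,3-bis(trimethylsilyloxy)buta-1,3-diene | COC(O[Si](C)(C)C)=CC(=C)O[Si](C)(C)C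
A8 | alternative 3 | (2S)-2-[(3S)-3,8-bis(benzyloxy)-2,2-dimethylchroman-6-yl]-5,7-dihydroxychroman-4-one | CC1(C)Oc2c(OCc3ccccc3)cc([C@@H]3CC(=O)c4c(O)cc(O)cc4O3)cc2C[C@@H]1OCc1ccccc1
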